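**Plan**

1. Retrosynthesis: the two prenyl groups go back to allyl groups (cross-metathesis, last step) and the 4'-OH to its acetate. Ring C is then cut at O1–C2 and at C4–C4a, giving the resorcinol 6 and the (R)-β-hydroxy ester 11.
2. Enabling feature: in ring A, C4a is the only unsubstituted carbon. It lies between C5–OH and C8a–O1, and the C6/C8 side chains and C7–OMe sit symmetrically about the C4a···C7 axis. The A-ring precursor is therefore a symmetric resorcinol with two equivalent OH groups and one C–H between them; either oxygen can become O1, and the other becomes the chelated 5-OH.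
3. Forward, ring A: methyl 2,6-dihydroxy-4-methoxybenzoate is bis-O-allylated, rearranged by a double Claisen reaction (the ester blocks the later C4a) and then hydrolysed and decarboxylated to 6. Ring B unit: O-acetylvanillic acid is converted to a β-keto ester and reduced by asymmetric transfer hydrogenation to 11.
4. Ring C, the only ring formed in the route, is closed in one flask by Mitsunobu etherification (O1–C2) followed by Friedel–Crafts cycloacylation (C4–C4a). Deacetylation and double cross-metathesis finish the route.
5. Stereochemistry: C2 is the only stereocentre. It is set as the (R)-carbinol by the catalyst in step 5 and inverted to (S) in the Mitsunobu displacement; the 4'-acetoxy group keeps the benzylic carbon from ionising.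

Key step: step 6

Remark: allyl groups are carried as acid-stable precursors of the prenyl groups; 1, 7 and potassium mono-tert-butyl malonate are taken as catalogue chemicals.

**Route**

Step 1
Reactants: 1 methyl 2,6-dihydroxy-4-methoxybenzoate
Product: 2 methyl 4-methoxy-2,6-bis(prop-2-enyloxy)benzoate
Conditions: allyl bromide (3 equiv), K2CO3, DMF, 60 °C
Reagents that add atoms: allyl bromide, C=CCBr
Why: Double Williamson etherification; excess allyl bromide and carbonate in DMF should alkylate both chelated phenols, and the methyl ester is inert to these conditions.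

Step 2
Reactants: 2 methyl 4-methoxy-2,6-bis(prop-2-enyloxy)benzoate
Product: 4 methyl 2,6-dihydroxy-4-methoxy-3,5-di(prop-2-enyl)benzoate, via mono-Claisen phenol 3 (not isolated)
Conditions: PhNEt2, 195 °C
Reagents that add atoms: none
Why: Two consecutive aromatic Claisen rearrangements ([3,3]-sigmatropic shift, then tautomerisation); one ortho position of each allyloxy group carries the ester, so each allyl group can only end at C-3 or C-5, directly or by the Claisen–Cope path through the blocked carbon.

Step 3
Reactants: 4 methyl 2,6-dihydroxy-4-methoxy-3,5-di(prop-2-enyl)benzoate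
Product: 6 5-methoxy-4,6-di(prop-2-enyl)benzene-1,3-diol, via free benzoic acid 5 (not isolated)
Conditions: NaOH, MeOH–H2O, reflux (Ar); then aq. HCl to pH 2, 60 °C
Reagents that add atoms: none
Why: Saponification followed by protodecarboxylation of the electron-rich 2,6-dihydroxybenzoic acid (ipso-protonation, loss of CO2) removes the blocking group and leaves the single ring C–H between the two hydroxyls.

Step 4
Reactants: 7 4-acetoxy-3-methoxybenzoic acid
Product: 10 tert-butyl 3-(4-acetoxy-3-methoxyphenyl)-3-oxopropanoate, via aroyl chloride 8 (not isolated), via acylmalonic half-ester 9 (not isolated)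
Conditions: (COCl)2, cat. DMF, CH2Cl2, 0 °C → rt; then KO2CCH2CO2tBu, MgCl2, Et3N, MeCN, 0 °C → rt; aq. HCl work-up
Reagents that add atoms: potassium 3-tert-butoxy-3-oxopropanoate, CC(C)(C)OC(=O)CC(=O)[O-].[K+]
Why: Acid chloride formation, then C-acylation of the magnesium enolate of a malonate half-ester (decarboxylative Claisen-type condensation); the chelated enolate should attack the acid chloride in preference to the aryl acetate, and the acylmalonic acid loses CO2 on acidification.

Step 5
Reactants: 10 tert-butyl 3-(4-acetoxy-3-methoxyphenyl)-3-oxopropanoate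
Product: 11 tert-butyl (3R)-3-(4-acetoxy-3-methoxyphenyl)-3-hydroxypropanoate
Conditions: RuCl[(R,R)-TsDPEN](p-cymene) (1 mol %), HCO2H–Et3N (5:2), EtOAc, 30 °C
Reagents that add atoms: none
Why: Asymmetric transfer hydrogenation of an aryl ketone with a Ru(II)–arene–TsDPEN catalyst (bifunctional hydride transfer with aryl recognition); the (R,R)-ligand is expected to give the (R)-carbinol by the aryl-ketone model, and the aryl acetate and tert-butyl ester should not react with formate.

Step 6
Reactants: 6 5-methoxy-4,6-di(prop-2-enyl)benzene-1,3-diol (2 equiv) and 11 tert-butyl (3R)-3-(4-acetoxy-3-methoxyphenyl)-3-hydroxypropanoate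
Product: 15 (2S)-2-(4-acetoxy-3-methoxyphenyl)-5-hydroxy-7-methoxy-6,8-di(prop-2-enyl)chroman-4-one, via aryl ether tert-butyl ester 12 (not isolated), via aryl ether acid 13 (not isolated), via mixed trifluoroacetic anhydride 14 (not isolated)
Conditions: PPh3, DIAD, toluene, 0 °C → rt; then CH2Cl2, TFA, 0 °C → rt; then TFAA, 0 °C; MeOH, then aq. NaHCO3
Reagents that add atoms: none
Why: The PPh3/DIAD betaine turns the benzylic hydroxyl of 11 into an oxyphosphonium leaving group that one of the two equivalent phenolic oxygens of 6 displaces (SN2) to give ether 12; TFA then frees the acid 13, TFAA converts it into the mixed anhydride 14, and this acylium equivalent attacks the only unsubstituted ring carbon, which lies between the new ether oxygen and the remaining hydroxyl. The closest known reaction types are the Mitsunobu aryl etherification of benzylic β-hydroxy esters and the Friedel–Crafts cycloacylation of 3-aryloxypropanoic acids to chroman-4-ones, telescoped here into a formal [3+3] annulation. Ring C is closed in the second stage by a 6-exo-trig electrophilic aromatic acylation. The new stereocentre C-2 is set by inversion of the (R)-carbinol of 11, which gives (S); the para-acetoxy group, in place of a free or alkylated phenol oxygen, destabilises the benzylic cation and should keep both the displacement and the acid treatment from ionising this carbon. The step needs O- over C-alkylation, mono- over bis-etherification and a single site of acylation: phenols react at oxygen under Mitsunobu conditions, 6 is used in excess (the surplus is recoverable after the methanolic work-up), and the symmetry of 6 leaves one ring C–H and two equivalent oxygens, so no regioisomer can form. Allyl groups are used in place of prenyl groups because they tolerate TFA, and the methanol quench cleaves any phenolic trifluoroacetate.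

Step 7
Reactants: 15 (2S)-2-(4-acetoxy-3-methoxyphenyl)-5-hydroxy-7-methoxy-6,8-di(prop-2-enyl)chroman-4-one
Product: 16 (2S)-5-hydroxy-2-(4-hydroxy-3-methoxyphenyl)-7-methoxy-6,8-di(prop-2-enyl)chroman-4-one
Conditions: HCl (0.3 M) in MeOH, rt
Reagents that add atoms: none
Why: Acid-catalysed transesterification (methanolysis) of the aryl acetate; no phenoxide is formed, so the base-triggered ring opening that racemises flavanones is avoided, and allyl groups, unlike prenyl groups, tolerate the acid.

Step 8
Reactants: 16 (2S)-5-hydroxy-2-(4-hydroxy-3-methoxyphenyl)-7-methoxy-6,8-di(prop-2-enyl)chroman-4-one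
Product: 17 (2S)-5-hydroxy-2-(4-hydroxy-3-methoxyphenyl)-7-methoxy-6,8-bis(3-methylbut-2-enyl)chroman-4-one
Conditions: (H2IMes)(PCy3)Cl2Ru=CHPh (5 mol %), 2-methylbut-2-ene (excess), CH2Cl2, 40 °C
Reagents that add atoms: 2-methylbut-2-ene, CC=C(C)C
Why: Double olefin cross-metathesis of the two terminal allyl groups with excess 2-methylbut-2-ene should convert each into a prenyl group with loss of propene; the conditions are neutral, so C-2 and the free phenols should be unaffected.

**Compound list**

1 | methyl 2,6-dihydroxy-4-methoxybenzoate | COC(=O)c1c(O)cc(OC)cc1O | starting material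
2 | methyl 4-methoxy-2,6-bis(prop-2-enyloxy)benzoate | COC(=O)c1c(OCC=C)cc(OC)cc1OCC=C | intermediate
3 | methyl 2-hydroxy-4-methoxy-3-(prop-2-enyl)-6-(prop-2-enyloxy)benzoate | COC(=O)c1c(O)c(CC=C)c(OC)cc1OCC=C | intermediate
4 | methyl 2,6-dihydroxy-4-methoxy-3,5-di(prop-2-enyl)benzoate | COC(=O)c1c(O)c(CC=C)c(OC)c(CC=C)c1O | intermediate
5 | 2,6-dihydroxy-4-methoxy-3,5-di(prop-2-enyl)benzoic acid | OC(=O)c1c(O)c(CC=C)c(OC)c(CC=C)c1O | intermediate
6 | 5-methoxy-4,6-di(prop-2-enyl)benzene-1,3-diol | COc1c(CC=C)c(O)cc(O)c1CC=C | intermediate
7 | 4-acetoxy-3-methoxybenzoic acid | COc1cc(C(=O)O)ccc1OC(C)=O | starting material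
8 | 4-acetoxy-3-methoxybenzoyl chloride | COc1cc(C(Cl)=O)ccc1OC(C)=O | intermediate
9 | 2-(4-acetoxy-3-methoxybenzoyl)-3-tert-butoxy-3-oxopropanoic acid (magnesium chelate in the flask) | COc1cc(C(=O)C(C(=O)O)C(=O)OC(C)(C)C)ccc1OC(C)=O | intermediate
10 | tert-butyl 3-(4-acetoxy-3-methoxyphenyl)-3-oxopropanoate | COc1cc(C(=O)CC(=O)OC(C)(C)C)ccc1OC(C)=O | intermediate
11 | tert-butyl (3R)-3-(4-acetoxy-3-methoxyphenyl)-3-hydroxypropanoate | COc1cc([C@H](O)CC(=O)OC(C)(C)C)ccc1OC(C)=O | intermediate
12 | tert-butyl (3S)-3-(4-acetoxy-3-methoxyphenyl)-3-[5-hydroxy-3-methoxy-2,4-di(prop-2-enyl)phenoxy]propanoate | COc1cc([C@@H](Oc2cc(O)c(CC=C)c(OC)c2CC=C)CC(=O)OC(C)(C)C)ccc1OC(C)=O | intermediate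
13 | (3S)-3-(4-acetoxy-3-methoxyphenyl)-3-[5-hydroxy-3-methoxy-2,4-di(prop-2-enyl)phenoxy]propanoic acid | COc1cc([C@@H](Oc2cc(O)c(CC=C)c(OC)c2CC=C)CC(=O)O)ccc1OC(C)=O | intermediate
14 | mixed anhydride of acid 13 with trifluoroacetic acid | COc1cc([C@@H](Oc2cc(O)c(CC=C)c(OC)c2CC=C)CC(=O)OC(=O)C(F)(F)F)ccc1OC(C)=O | intermediate
15 | (2S)-2-(4-acetoxy-3-methoxyphenyl)-5-hydroxy-7-methoxy-6,8-di(prop-2-enyl)chroman-4-one | COc1cc([C@@H]2CC(=O)c3c(O)c(CC=C)c(OC)c(CC=C)c3O2)ccc1OC(C)=O | intermediate
16 | (2S)-5-hydroxy-2-(4-hydroxy-3-methoxyphenyl)-7-methoxy-6,8-di(prop-2-enyl)chroman-4-one | COc1cc([C@@H]2CC(=O)c3c(O)c(CC=C)c(OC)c(CC=C)c3O2)ccc1O | intermediate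
17 | (2S)-5-hydroxy-2-(4-hydroxy-3-methoxyphenyl)-7-methoxy-6,8-bis(3-methylbut-2-enyl)chroman-4-one | COc1cc([C@@H]2CC(=O)c3c(O)c(CC=C(C)C)c(OC)c(CC=C(C)C)c3O2)ccc1O | target

**Step count and risks**

Total step count: 8. Longest linear sequence: 6 steps (steps 1, 2, 3, 6, 7, 8, from compound 1).

Steps most likely to fail:

Step 6. The activated benzylic alcohol may eliminate to the cinnamate faster than the hindered, only moderately acidic phenol substitutes it. Partial ionisation at the benzylic carbon, in the displacement or under TFA, would erode the enantiomeric purity, and tert-butyl cation released in the ester cleavage may alkylate the electron-rich ring. The fallback reverses the order of bond formation and takes the configuration from a separation. It sets out from 6, which is C-acylated at its free ring position with (2E)-3-(4-acetoxy-3-methoxyphenyl)prop-2-enoyl chloride F1 (made from commercial O-acetylferulic acid with oxalyl chloride) under AlCl3 in nitrobenzene–CH2Cl2 at 0 °C to rt (Friedel–Crafts acylation). This should give the 2',6'-dihydroxychalcone F2, which closes by intramolecular oxa-Michael addition (catalytic NaOAc, EtOH) to the racemic flavanone F3. Preparative chromatography on a chiral stationary phase separates 15 from its (2R)-enantiomer F4; F4 can be returned to F3 with catalytic base (ring opening to F2 and reclosure) and resubmitted. The route is rejoined at 15.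

Step 8. The double cross-metathesis may stop short, and ruthenium hydrides may shift allyl to propenyl double bonds, both favoured if the free guaiacol-type phenol slows the catalyst; the mono-prenyl and propenyl congeners would be hard to remove from the final compound. The fallback changes the order of the last two operations and the deprotection chemistry. It sets out from 15, where cross-metathesis with 2-methylbut-2-ene is run on the acetate (no free B-ring phenol) to give the diprenyl acetate F5, which is purified at this stage. The acetate is then removed under neutral conditions (NH4OAc, MeOH–H2O, rt; acid is avoided once prenyl groups are present), and the route is rejoined at 17.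

Step 3. Acyl substitution at the ester may be slow, because the carbonyl is shielded by two ortho substituents and deactivated in the bis-phenoxide; prolonged hot base could then cause allyl-to-propenyl migration and oxidative degradation of the electron-rich ring. The fallback attacks the ester methyl carbon instead of the carbonyl. It sets out from 4, where SN2 O-demethylation with LiI in pyridine at reflux should give the lithium carboxylate F6. Acidification gives acid 5, where the route is rejoined, and 5 loses CO2 on warming as before.

**Further compounds**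

F1 | step 6 | (2E)-3-(4-acetoxy-3-methoxyphenyl)prop-2-enoyl chloride | COc1cc(/C=C/C(Cl)=O)ccc1OC(C)=O
F2 | step 6 | (2E)-3-(4-acetoxy-3-methoxyphenyl)-1-[2,6-dihydroxy-4-methoxy-3,5-di(prop-2-enyl)phenyl]prop-2-en-1-one | COc1cc(/C=C/C(=O)c2c(O)c(CC=C)c(OC)c(CC=C)c2O)ccc1OC(C)=O
F3 | step 6 | racemic 2-(4-acetoxy-3-methoxyphenyl)-5-hydroxy-7-methoxy-6,8-di(prop-2-enyl)chroman-4-one | COc1cc(C2CC(=O)c3c(O)c(CC=C)c(OC)c(CC=C)c3O2)ccc1OC(C)=O
F4 | step 6 | (2R)-2-(4-acetoxy-3-methoxyphenyl)-5-hydroxy-7-methoxy-6,8-di(prop-2-enyl)chroman-4-one | COc1cc([C@H]2CC(=O)c3c(O)c(CC=C)c(OC)c(CC=C)c3O2)ccc1OC(C)=O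
F5 | step 8 | (2S)-2-(4-acetoxy-3-methoxyphenyl)-5-hydroxy-7-methoxy-6,8-bis(3-methylbut-2-enyl)chroman-4-one | COc1cc([C@@H]2CC(=O)c3c(O)c(CC=C(C)C)c(OC)c(CC=C(C)C)c3O2)ccc1OC(C)=O
F6 | step 3 | lithium 2,6-dihydroxy-4-methoxy-3,5-di(prop-2-enyl)benzoate | [Li+].[O-]C(=O)c1c(O)c(CC=C)c(OC)c(CC=C)c1O
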